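Readings and results come from a simulation for an exercise; the scatter is artificial.

The east run stalled at 46% substrate by 40.0 h, while the north-west run, with 5 mM of free catalyst against 3.8 mM, was down to 10% by 25.0 h. That comparison was where I started on your hunch that slow feeding would be kinder to the flask.

in all of them: second catalyst 2.5 mM

|  | substrate | partner | free catalyst | impurity | remark | time |
|---|---|---|---|---|---|---|
| north-west | 0.10 M | 0.12 M | 5 mM | 3.1 mM | run made earlier |  |
| south | 0.10 M | 0.12 M | 2.5 mM | 3.1 mM | run made earlier |  |
| east | 0.10 M | 0.12 M | 3.8 mM | 3.1 mM | run made earlier |  |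
| south-west | 0.10 M | 0.12 M | 5 mM | 1.6 mM | run made earlier |  |
| Friday's | 0.10 M (fed, over 25 h) | 0.120 M | 5.0 mM | 3.1 mM | all else is in the flask from the start; the feed brings no volume worth counting | 40 h |
| Thursday's | 0.10 M | 0.120 M (fed, over 25 h) | 5.0 mM | 3.1 mM | all else is in the flask from the start; the feed brings no volume worth counting | 40 h |
| Monday's | 0.10 M | 0.120 M | 5.0 mM | 3.1 mM | everything together at the start | 40 h |

| run | time / h | target / % | substrate / % |
|---|---|---|---|
| north-west | 2.00 | 7 | 67 |
| north-west | 6.00 | 25 | 38 |
| north-west | 12.0 | 49 | 18 |
| north-west | 15.0 | 55 | 17 |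
| north-west | 25.0 | 80 | 10 |
| south | 4.00 | 0 | 99 |
| south | 10.0 | 0 | 102 |
| south | 20.0 | 0 | 102 |
| south | 30.0 | 0 | 97 |
| south | 40.0 | 4 | 98 |
| east | 3.00 | 11 | 78 |
| east | 6.00 | 16 | 68 |
| east | 12.0 | 37 | 56 |
| east | 20.0 | 47 | 48 |
| east | 40.0 | 56 | 46 |
| south-west | 3.00 | 10 | 35 |
| south-west | 6.00 | 28 | 19 |
| south-west | 12.0 | 52 | 10 |
| south-west | 20.0 | 71 | 4 |
| south-west | 40.0 | 98 | 4 |

(standard deviation of a reading: 2 percentage points)

- the best flask by amount of target, in percent of the substrate charged; "all alike" if 1.5 percentage points covers them all (Friday's / Thursday's / Monday's / all alike)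
- amount of target at the end, in percent of the substrate charged, Friday's
- amount of target at the end, in percent of the substrate charged, Thursday's
- amount of target at the end, in percent of the substrate charged, Monday's



The south run, with 2.5 mM of free catalyst against 3.1 mM of impurity, showed 4% target at 40.0 h. So I took the impurity to remove its own amount of free catalyst, and I took the survivors to die on a clock. East gave that clock, as its whole logarithmic fall in substrate over its early rate constant:

lifetime = 3.00 h × (ln-fall to 46%) / (ln-fall to 78%) = 9.38 h

I carried this reading as the catalyst lifetime, the time for which surviving free catalyst goes on turning substrate over. The crossing I watched was lifetime against feed time.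

In Friday's flask the feed runs 25 h, longer than the lifetime, so I counted the share of the feed that met living catalyst:

share = 9.38 h / 25 h = 37.5%

Monday's flask has its substrate present from the start, so I scaled east's fall by surviving catalyst, 1.90 mM against 0.700 mM:

substrate left = 12.2%, target = 87.8%

East, north-west, south and south-west each held partner at 0.12 M from the start, so they gave me no reading of a partner feed, and I made no reckoning for Thursday's flask.

The forecast, higher than my share on Friday's and higher than my target on Monday's, gave 47%, 87% and 89% for Friday's, Thursday's and Monday's, with Monday's best, reasoning that “fed substrate arrives after the catalyst has died”.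

The flasks gave 43.8% for Friday's, 87.1% for Thursday's and 92.1% for Monday's, so Monday's came out best.

    substrate + free catalyst → free catalyst + open intermediate (k = 0.0350 M⁻¹ s⁻¹)
    second catalyst + open intermediate ⇌ catalyst intermediate (K = 1300 M⁻¹, k = 0.0870 M⁻¹ s⁻¹)
    partner + catalyst intermediate → second catalyst + target (k = 0.00640 M⁻¹ s⁻¹)
    free catalyst + impurity → spent catalyst A (k = 9.90 M⁻¹ s⁻¹)
    partner + free catalyst → spent catalyst B (k = 2.90 × 10⁻⁴ M⁻¹ s⁻¹)

In this scheme free catalyst is lost to spent catalyst B at a rate proportional to [partner], so the lifetime stretches as [partner] falls. The neighbouring flask is Friday's with 0.048 M of partner. Scaling on the charge gave a lifetime of 23.4 h, still shorter than the feed, and a share of 93.6%. After 40.0 h that flask had consumed 91.4% of its substrate. Its target stood at 39.2%, with 49.8% of the substrate charged held as open intermediate.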